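**Assumption:** enolisable intermediates 3 and 5 to 7 are used as tautomer and epimer mixtures (their stereocentres are erased in step 3), and any 7 that lactonises early converges on 8 under the conditions of step 3.

## Retrosynthetic overview (disconnections listed from the starting materials upward)

1. 1 + 2 give 3: the last C–C bond of the open-chain 3,5-diketo ester that will become the 2-pyranone (ring left open on purpose).
2. 3 + 4 (ring A, bought as phloroacetophenone) give, through 5 and 6, the bridged adduct 7: the CH2 bridge, by Mannich/Michael methylene transfer.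
3. 7 gives, through 8 and 9, the chromone 10 (key disconnection): the 2-pyranone ring and ring C (as a chromone) are closed together in one operation; no stereocentre yet.
4. 10 + 11 give 12: the C8–acyl bond, by Friedel–Crafts acylation at the last free position of ring A.
5. 12 + 13 (ring B) give 14: the C2–aryl bond and the only stereocentre, by enantioselective conjugate arylation. Ring order: A (bought), then 2-pyranone and C together, then B attached.

## Route

Step 1
Reactants: 1 methyl 3-oxopentanoate; 2 N-methoxy-N-methylpropanamide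
Product: 3 methyl 4-methyl-3,5-dioxoheptanoate
Conditions: NaH (1.1 equiv), THF, 0 °C; n-BuLi (1.05 equiv), 0 °C; then 2, −78 → 0 °C; cold 1 M HCl
Reagents that add atoms: none
Why: γ-Acylation of the β-keto ester dianion (Huckin–Weiler dianion chemistry) with a Weinreb amide, whose chelated adduct stops at the ketone and keeps the more acidic product from consuming dianion; the new C4 centre is enolisable and of no consequence.

Step 2
Reactants: 3 methyl 4-methyl-3,5-dioxoheptanoate; 4 1-(2,4,6-trihydroxyphenyl)ethan-1-one (phloroacetophenone)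
Product: 7 methyl 2-[(3-acetyl-2,4,6-trihydroxyphenyl)methyl]-4-methyl-3,5-dioxoheptanoate, via Mannich base 5 (not isolated), via methylidene keto ester 6 (not isolated)
Conditions: [Me2N=CH2]I (1.05 equiv), MeCN, 0 °C → rt; then 4 (1.5 equiv), 65 °C
Reagents that add atoms: N,N-dimethylmethylideneammonium iodide (Eschenmoser's salt), C=[N+](C)C.[I-]
Why: Mannich reaction at the unhindered C2 methylene, thermal loss of dimethylamine to the α-methylidene β-keto ester and Friedel–Crafts-type Michael addition of the phloroglucinol nucleus (two equivalent free positions), the methylene-bridging tactic used for pyranone–acylphloroglucinol natural products; a Mannich adduct at the hindered C4 methine cannot eliminate and reverts, and no lasting stereocentre is made.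

Step 3
Reactants: 7 methyl 2-[(3-acetyl-2,4,6-trihydroxyphenyl)methyl]-4-methyl-3,5-dioxoheptanoate
Product: 10 3-[(5,7-dihydroxy-4-oxo-4H-chromen-6-yl)methyl]-6-ethyl-4-hydroxy-5-methyl-2H-pyran-2-one, via pyranone ketone 8 (not isolated), via enaminone 9 (not isolated)
Conditions: t-BuOCH(NMe2)2 (5 equiv), DBU (1.5 equiv), toluene/DMF 4:1, 90 °C; then 1 M HCl, THF, rt
Reagents that add atoms: tert-butoxybis(dimethylamino)methane (Bredereck's reagent), CC(C)(C)OC(N(C)C)N(C)C
Why: Proposed new method: under DBU the C5 enolate oxygen of the 3,5-diketo ester attacks the methyl ester (the standard base-mediated lactonisation to a 4-hydroxy-2-pyranone) while Bredereck's reagent turns the only methyl ketone into its enaminone, and on acidification the less hindered hydroxyl (flanked by H rather than by the pyranonylmethyl group) adds to the enaminone and expels dimethylamine (enaminone chromone synthesis), so two individually precedented annulations run in one flask and close both oxygen heterocycles; no stereocentre is formed and the epimerisable centres of 7 are erased.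

Step 4
Reactants: 10 3-[(5,7-dihydroxy-4-oxo-4H-chromen-6-yl)methyl]-6-ethyl-4-hydroxy-5-methyl-2H-pyran-2-one; 11 3-methylbut-2-enoyl chloride
Product: 12 3-{[5,7-dihydroxy-8-(3-methylbut-2-enoyl)-4-oxo-4H-chromen-6-yl]methyl}-6-ethyl-4-hydroxy-5-methyl-2H-pyran-2-one
Conditions: AlCl3 (5 equiv), 11 (1.2 equiv), PhNO2, 0 °C → rt; cold 1 M HCl work-up
Reagents that add atoms: none
Why: Friedel–Crafts acylation at C8, the only unsubstituted position of ring A and the site at which 5,7-dihydroxybenzopyranones take α,β-unsaturated acyl chlorides with AlCl3; the open enone is kept because no base is present to trigger oxa-Michael closure onto the 7-hydroxyl, and no stereocentre is formed.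

Step 5
Reactants: 12 3-{[5,7-dihydroxy-8-(3-methylbut-2-enoyl)-4-oxo-4H-chromen-6-yl]methyl}-6-ethyl-4-hydroxy-5-methyl-2H-pyran-2-one; 13 phenylboronic acid
Product: 14 3-{[(2S)-5,7-dihydroxy-8-(3-methylbut-2-enoyl)-4-oxo-2-phenyl-3,4-dihydro-2H-chromen-6-yl]methyl}-6-ethyl-4-hydroxy-5-methyl-2H-pyran-2-one
Conditions: Pd(OCOCF3)2 (10 mol%), (R)-4-tert-butyl-2-(pyridin-2-yl)-4,5-dihydro-1,3-oxazole [(R)-t-BuPyOx] (12 mol%), NH4PF6 (30 mol%), 13 (3 equiv), H2O (5 equiv), ClCH2CH2Cl, 60 °C
Reagents that add atoms: none
Why: Pd-catalysed enantioselective conjugate addition of an arylboronic acid to a chromone (Hayashi–Miyaura-type 1,4-addition with a pyridine–oxazoline ligand), in which the ligand-bound phenylpalladium inserts into one face of C2=C3 and sets C2 as S (the (R)-ligand is assigned by transposing the known facial preference for cyclic enones onto the chromone and must be confirmed on a model chromone), while the β,β-disubstituted acyclic enone and the 2-pyranone are poor acceptors and the acidic, base-free medium prevents retro-oxa-Michael racemisation.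

## Compound list

1 | methyl 3-oxopentanoate | CCC(=O)CC(=O)OC | starting material
2 | N-methoxy-N-methylpropanamide | CCC(=O)N(C)OC | starting material
3 | methyl 4-methyl-3,5-dioxoheptanoate (racemic, keto–enol mixture) | CCC(=O)C(C)C(=O)CC(=O)OC | intermediate
4 | 1-(2,4,6-trihydroxyphenyl)ethan-1-one | CC(=O)c1c(O)cc(O)cc1O | starting material
5 | methyl 2-[(dimethylamino)methyl]-4-methyl-3,5-dioxoheptanoate (epimer mixture) | CCC(=O)C(C)C(=O)C(CN(C)C)C(=O)OC | intermediate
6 | methyl 4-methyl-2-methylidene-3,5-dioxoheptanoate (racemic) | CCC(=O)C(C)C(=O)C(=C)C(=O)OC | intermediate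
7 | methyl 2-[(3-acetyl-2,4,6-trihydroxyphenyl)methyl]-4-methyl-3,5-dioxoheptanoate (epimer mixture) | CCC(=O)C(C)C(=O)C(Cc1c(O)cc(O)c(C(C)=O)c1O)C(=O)OC | intermediate
8 | 3-[(3-acetyl-2,4,6-trihydroxyphenyl)methyl]-6-ethyl-4-hydroxy-5-methyl-2H-pyran-2-one | CCc1oc(=O)c(Cc2c(O)cc(O)c(C(C)=O)c2O)c(O)c1C | intermediate
9 | 3-({3-[(2E)-3-(dimethylamino)prop-2-enoyl]-2,4,6-trihydroxyphenyl}methyl)-6-ethyl-4-hydroxy-5-methyl-2H-pyran-2-one | CCc1oc(=O)c(Cc2c(O)cc(O)c(C(=O)/C=C/N(C)C)c2O)c(O)c1C | intermediate
10 | 3-[(5,7-dihydroxy-4-oxo-4H-chromen-6-yl)methyl]-6-ethyl-4-hydroxy-5-methyl-2H-pyran-2-one | CCc1oc(=O)c(Cc2c(O)cc3occc(=O)c3c2O)c(O)c1C | intermediate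
11 | 3-methylbut-2-enoyl chloride | CC(C)=CC(=O)Cl | starting material
12 | 3-{[5,7-dihydroxy-8-(3-methylbut-2-enoyl)-4-oxo-4H-chromen-6-yl]methyl}-6-ethyl-4-hydroxy-5-methyl-2H-pyran-2-one | CCc1oc(=O)c(Cc2c(O)c(C(=O)C=C(C)C)c3occc(=O)c3c2O)c(O)c1C | intermediate
13 | phenylboronic acid | OB(O)c1ccccc1 | starting material
14 | 3-{[(2S)-5,7-dihydroxy-8-(3-methylbut-2-enoyl)-4-oxo-2-phenyl-3,4-dihydro-2H-chromen-6-yl]methyl}-6-ethyl-4-hydroxy-5-methyl-2H-pyran-2-one | CCc1oc(=O)c(Cc2c(O)c(C(=O)C=C(C)C)c3c(c2O)C(=O)C[C@@H](c2ccccc2)O3)c(O)c1C | target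

## Step count and risks

Total steps: 5. Longest linear sequence: 5 (1 → 3 → 7 → 10 → 12 → 14).

The three steps most likely to fail are steps 3, 4 and 5.

(i) Step 3 is the least secure. The two annulations may not tolerate each other in one flask, and the chromone could close through the hydroxyl next to the bridge, giving the 8-substituted isomer. The fallback sets out from 3 and 4 and comes back at 12, bypassing steps 2 to 4, with the rings closed separately in an order that fixes the regiochemistry by symmetry.
- 3 is lactonised (DBU, toluene, reflux) to 6-ethyl-4-hydroxy-5-methyl-2H-pyran-2-one F1.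
- 4 is taken with Bredereck's reagent and then HCl through (2E)-3-(dimethylamino)-1-(2,4,6-trihydroxyphenyl)prop-2-en-1-one F2 to 5,7-dihydroxy-4H-chromen-4-one F3; either ortho hydroxyl gives the same chromone.
- F3 is acylated with 11 and AlCl3, by analogy with 5,7-dihydroxycoumarins at C8, to 5,7-dihydroxy-8-(3-methylbut-2-enoyl)-4H-chromen-4-one F4.
- F1 and Eschenmoser's salt give 3-[(dimethylamino)methyl]-6-ethyl-4-hydroxy-5-methyl-2H-pyran-2-one F5. On warming with F4 this loses dimethylamine to 6-ethyl-5-methyl-3-methylidene-2H-pyran-2,4(3H)-dione F6, which alkylates C6, the only free position of F4, to give 12.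

(ii) Step 4 may fail because the new enone closes onto the 7-hydroxyl to a 2,2-dimethylchromanone under AlCl3. The fallback sets out from 10 and comes back at 12, installing the acyl group saturated and unveiling the alkene under neutral conditions.
- 10 is acylated with 3-methylbutanoyl chloride and AlCl3 to 3-{[5,7-dihydroxy-8-(3-methylbutanoyl)-4-oxo-4H-chromen-6-yl]methyl}-6-ethyl-4-hydroxy-5-methyl-2H-pyran-2-one F7.
- PhSeCl in EtOAc at rt selenenylates the only enolisable ketone to 3-({5,7-dihydroxy-8-[3-methyl-2-(phenylselanyl)butanoyl]-4-oxo-4H-chromen-6-yl}methyl)-6-ethyl-4-hydroxy-5-methyl-2H-pyran-2-one F8.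
- H2O2 and pyridine in CH2Cl2 at 0 °C effect selenoxide syn-elimination toward the isopropyl methine to give 12.
- If acid cleavage of the methylene bridge is the problem instead, the order used in the fallback for step 3 (acylation before bridging) applies.

(iii) Step 5 may fail through competing arylation of the 3-methylbut-2-enoyl enone, catalyst inhibition by the acidic hydroxyls, or low selectivity on so crowded a chromone. The fallback sets out from 10 and comes back at 14, setting the stereocentre before the second enone exists.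
- 10 is arylated with 13 under the same Pd(OCOCF3)2/(R)-t-BuPyOx conditions to 3-{[(2S)-5,7-dihydroxy-4-oxo-2-phenyl-3,4-dihydro-2H-chromen-6-yl]methyl}-6-ethyl-4-hydroxy-5-methyl-2H-pyran-2-one F9.
- F9 is acylated at C8, its only free ring A position, with 11 and TiCl4 in CH2Cl2 at −20 °C (acidic, base-free, so the flavanone is not opened) to give 14.

## Further compounds

F1 | step 3 | 6-ethyl-4-hydroxy-5-methyl-2H-pyran-2-one | CCc1oc(=O)cc(O)c1C
F2 | step 3 | (2E)-3-(dimethylamino)-1-(2,4,6-trihydroxyphenyl)prop-2-en-1-one | CN(C)/C=C/C(=O)c1c(O)cc(O)cc1O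
F3 | step 3 | 5,7-dihydroxy-4H-chromen-4-one | O=c1ccoc2cc(O)cc(O)c12
F4 | step 3 | 5,7-dihydroxy-8-(3-methylbut-2-enoyl)-4H-chromen-4-one | CC(C)=CC(=O)c1c(O)cc(O)c2c(=O)ccoc12
F5 | step 3 | 3-[(dimethylamino)methyl]-6-ethyl-4-hydroxy-5-methyl-2H-pyran-2-one | CCc1oc(=O)c(CN(C)C)c(O)c1C
F6 | step 3 | 6-ethyl-5-methyl-3-methylidene-2H-pyran-2,4(3H)-dione | CCC1=C(C)C(=O)C(=C)C(=O)O1
F7 | step 4 | 3-{[5,7-dihydroxy-8-(3-methylbutanoyl)-4-oxo-4H-chromen-6-yl]methyl}-6-ethyl-4-hydroxy-5-methyl-2H-pyran-2-one | CCc1oc(=O)c(Cc2c(O)c(C(=O)CC(C)C)c3occc(=O)c3c2O)c(O)c1C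
F8 | step 4 | 3-({5,7-dihydroxy-8-[3-methyl-2-(phenylselanyl)butanoyl]-4-oxo-4H-chromen-6-yl}methyl)-6-ethyl-4-hydroxy-5-methyl-2H-pyran-2-one | CCc1oc(=O)c(Cc2c(O)c(C(=O)C([Se]c4ccccc4)C(C)C)c3occc(=O)c3c2O)c(O)c1C
F9 | step 5 | 3-{[(2S)-5,7-dihydroxy-4-oxo-2-phenyl-3,4-dihydro-2H-chromen-6-yl]methyl}-6-ethyl-4-hydroxy-5-methyl-2H-pyran-2-one | CCc1oc(=O)c(Cc2c(O)cc3c(c2O)C(=O)C[C@@H](c2ccccc2)O3)c(O)c1C
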